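**Remarks on the chemistry**

- The target is read from its SMILES as epioritin-(4β→6)-epioritin-(4β→6)-epioritin-4α-ol: every unit is 2R,3R (2,3-cis), both interflavan bonds are 4β (3,4-trans), and the bottom unit carries a 4α-hydroxyl (all-cis, 2R,3R,4R, the teracacidin unit).
- Open-chain intermediates are described with the locants of the flavan atoms they become (C2 = carbinol carbon bearing ring B, C3 = benzyloxy carbon, C4 = carbinol carbon on the chloroarene).
- The C4 hydroxyl of the cyclisation substrate 13 is left free instead of being silylated. A lithium alkoxide there cannot reach the aryne (a four-membered ring would result), whereas a silyl ether 1,3 to the reacting alkoxide could migrate onto it.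

**Numbering key** (structures in the compound list): 1 benzyloxyacetic acid; 2 oxazolidinone auxiliary; 3 mixed anhydride; 4 glycolyl imide; 5 4-(benzyloxy)benzaldehyde; 6 boron enolate; 7 syn-aldol adduct; 8 N-methoxy-N-methylamide; 9 4-bromo-3-chlorophenol; 10 its benzyl ether; 11 arylmagnesium chloride; 12 β-hydroxy ketone; 13 open-chain diol (cyclisation substrate); 14 aryne; 15 C8 aryllithium; 16 C8 boronate; 17 flavan-4,8-diol; 18 tetra-O-benzyl monomer with free 4-OH; 19 its 4-O-silyl ether (acceptor); 20 6-bromo monomer; 21 its 4-acetate (capped donor); 22 dimer silyl ether; 23 dimer 4-ol; 24 dimer 4-acetate; 25 protected trimer; 26 trimer 4-ol; 27 target.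

## Analysis of the target

- The target is a trimeric 5-deoxy proanthocyanidin. It has three flavan units, each a dihydropyran ring C fused to a 7,8-dioxygenated ring A, with a 4-hydroxyphenyl ring B on C2.
- There are nine stereocentres. C2 and C3 of every unit are R,R with ring B and O3 cis. C4 of the top and of the middle unit is bonded to C6 of the next unit on the face opposite O3. C4 of the bottom unit carries a hydroxyl cis to O3.
- The free compound has nine phenolic hydroxyls, including three oxidation-prone C7/C8 catechol pairs. Every C4 is a benzylic carbon whose cation is stabilised by O7 (para to C4a) and O1, so the C4–O and C4–aryl bonds are acid-labile.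
- The difficulty is threefold: three nearly identical units must be joined at defined positions and faces; one benzylic hydroxyl must survive; and the 2,3-cis-3,4-cis pattern of the bottom unit is not the one that equilibration or hydride reduction of a flavanone-type precursor would favour.
- The 7,8-dioxygenation pattern also means each ring A has to be built.
- The strategy rests on one feature of ring A. The ring oxygen O1 sits on C8a and a hydroxyl sits on the neighbouring C8, which is itself flanked by the C7 oxygen. Both oxygens can therefore be delivered across a C8–C8a aryne made from a simple 3-alkoxychlorobenzene.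
- A second feature makes the assembly simple: in ring A only C6 is activated by two oxygens (ortho to O7, para to O1), so it is the single nucleophilic site of each unit.

## Retrosynthetic reasoning

**27 ← 26 ← 25.** The twelve O–benzyl bonds and the C6–Br bond of the top unit are cut last, in one hydrogenolysis, so that the catechol pairs appear only in the final step. The silyl ether on O4 of the bottom unit is removed one step earlier (25 to 26), while the molecule is still fully benzylated and robust.

**25 ← 24 + 19.** The bond C4(middle)–C6(bottom) is cut. C4 is a natural cation and C6 the natural nucleophile, so the forward reaction is ionisation of the C4 acetate of 24 and attack by C6 of 19 anti to the O3 benzyl ether, which gives the 4β bond. This joins a dimer and a monomer in one step.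

**24 ← 23 ← 22.** These are functional-group changes at O4 of the middle unit. The silyl ether that protected this position during the first coupling is exchanged for an acetate leaving group.

**22 ← 21 + 19.** The bond C4(top)–C6(middle) is cut by the same logic. Donor 21 carries bromine on C6 and so cannot add to itself. Acceptor 19 carries its C4 oxygen as a hindered silyl ether that should not ionise under the catalytic Lewis acid. Compound 19 therefore serves twice, as middle and as bottom unit.

**21 ← 20 ← 18 and 19 ← 18.** All three units are traced to the single monomer 18. The branches differ only in what is placed on C6 (bromine) and on O4 (acetyl or silyl).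

**18 ← 17.** The O8–benzyl bond is cut. The forward step has to distinguish a phenol from a secondary alcohol, which base strength does.

**17 ← 13 (key disconnection).** The bonds C8a–O1 and C8–O are cut. This removes ring C and the C8 oxygen together. It leaves a chloroarene with hydrogen at C8, and an open chain in which all three stereocentres can be set by acyclic stereocontrol. Forward, 13 is converted into aryne 14, the C2 alkoxide closes ring C to give aryllithium 15, and 15 is oxidised through boronate 16. Because the ring is closed at the aromatic carbon, no stereocentre is touched.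

**13 ← 12.** The C4–H bond is cut. A ketone at C4 is reduced with delivery of hydride from the C2 hydroxyl, which gives the 2,4-anti diol, that is, O4 anti to O3 in the chain and cis in the ring.

**12 ← 8 + 11 (11 ← 10 ← 9).** The bond C4–C4a is cut. It is made by acyl substitution of amide 8 with the aryl Grignard reagent 11, so ring A enters as a commercial bromochlorophenol.

**8 ← 7 ← 4 + 5 (4 ← 1 + 2).** The bond C2–C3 is cut by a syn glycolate aldol. The syn relation becomes 2,3-cis, the auxiliary 2 fixes the absolute configuration, and the aldol hydroxyl is exactly the oxygen that later attacks the aryne.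

## Alternatives that were turned down

**Alternative 1:** epoxide–arene cyclisation to grow the middle unit on C6.
- Disconnection: the C4–C4a bond of the middle unit, with the bond from its C4 to C6 of the bottom unit already in place.
- Forward key step: BF3·OEt2 would open the trans-epoxide A1 at its benzylic carbon. The free ortho carbon of the 4-bromo-2,3-bis(benzyloxy)phenyl ether would then attack with inversion in a 6-endo Friedel–Crafts closure to give A2.
- For it: the interflavan bond is never made between two molecules, so neither the site on ring A nor oligomer formation is an issue. C4 is meant to follow stereospecifically from the epoxide. The acetonide of the bottom unit guards the cis-3,4-diol more securely than the silyl ether of 19. On these three points it is stronger than the chosen route.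
- Against it: the epoxide carbon to be attacked sits on a ring A carbon ortho to O7 and para to O1. The epoxide should therefore ionise rather than be displaced, so inversion is no longer assured and a hydride shift to the carbonyl compound competes. Each new unit also needs its own chain, aryl ether and epoxide built on a finished unit, twice for a trimer, with extra pivalate and bromine handling.
- Comparison: the chosen route makes one monomer (18) and uses it three times. It pays for this with two intermolecular couplings, which are the established way of making this bond.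

**Alternative 2:** palladium–norbornene annulation of ring A onto the chain.
- Disconnection: both bonds from ring A to the three-carbon chain, C4–C4a and C8a–O1.
- Forward key step: a Catellani reaction with Pd(OAc)2, tri(2-furyl)phosphine, norbornene and Cs2CO3. The aryl iodide A3 would be alkylated at its free ortho position by the primary bromide A4, and the C2 alkoxide would close ring C at the ipso carbon to give A5.
- For it: both ring A oxygens are bought with A3, so no late oxygenation of C8 is needed. Two bonds form in one convergent step. On these points it is as strong as or stronger than the aryne route.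
- Against it: A5 has a methylene at C4, whereas every unit of the target carries oxygen or carbon there. Each unit would need a benzylic oxidation. For the bottom unit the hydroxyl must end up cis to O3, and no direct oxidation delivers that face. The ipso C–O termination with a secondary alkoxide also has to outrun β-hydride elimination of the palladium alkoxide.
- Comparison: the chosen route brings the C4 oxygen in from the chain with its configuration, for all three units.

**Alternative 3:** endo hetero-Diels–Alder reaction for the all-cis unit.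
- Disconnection: O1–C2 and C3–C4 of ring C of the bottom unit, a [4+2] cut.
- Forward key step: a chiral phosphoric acid would ionise the diallyl acetal A6 to the 4-allyloxy ortho-quinone methide, and the Z-enol pivalate A7 would add endo to give A8.
- For it: ring C and all three stereocentres come in one catalytic step from two achiral pieces, with ring A fully oxygenated. This reaches a monomer in fewer steps than the route to 18 and needs no auxiliary. In step economy it is the strongest of all four plans.
- Against it: three selectivities must hold at once (regiochemistry, endo/exo, and facial), and nothing in the substrates secures any of them. The two donors of the dienophile oppose each other, and the dienophile is a weakly nucleophilic Z-disubstituted enol ester. Acid can isomerise the Z-alkene, which would lead to the 2,3-trans series. The oxygen-substituted quinone methide is close to an oxocarbenium ion.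
- Comparison: the chosen route sets each stereocentre in a separate step with a well-understood transition state. Its one new step creates no stereocentre, so it can fail only in chemoselectivity.

Key step: step 7

## Route

Step 1
Reactants: 1 benzyloxyacetic acid; 2 (S)-4-benzyloxazolidin-2-one
Product: 4 (S)-4-benzyl-3-[(benzyloxy)acetyl]oxazolidin-2-one, via pivalic mixed anhydride 3 (not isolated)
Conditions: PivCl, Et3N, THF, −20 °C; then 2, LiCl, −20 °C → rt
Reagents that add atoms: none
Why: N-acylation of the oxazolidinone through the mixed pivalic anhydride; the hindered pivaloyl carbonyl directs attack to the glycolyl carbonyl and LiCl raises the nucleophilicity of the carbamate nitrogen.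

Step 2
Reactants: 4 (S)-4-benzyl-3-[(benzyloxy)acetyl]oxazolidin-2-one; 5 4-(benzyloxy)benzaldehyde
Product: 7 (S)-4-benzyl-3-[(2S,3R)-2-(benzyloxy)-3-[4-(benzyloxy)phenyl]-3-hydroxypropanoyl]oxazolidin-2-one, via dibutylboron Z-enolate 6 (not isolated)
Conditions: Bu2BOTf, Et3N, CH2Cl2, −78 → 0 °C; 5, −78 → 0 °C; pH 7 buffer, MeOH, 30% H2O2, 0 °C
Reagents that add atoms: none
Why: Evans syn aldol reaction; the Z-boron enolate reacts through a Zimmerman–Traxler chair with the imide carbonyls opposed and the aldehyde on the face away from the benzyl group of the auxiliary, which should set C3 (S in the adduct) and C2 (R) with the syn relation that becomes 2,3-cis.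

Step 3
Reactants: 7 (S)-4-benzyl-3-[(2S,3R)-2-(benzyloxy)-3-[4-(benzyloxy)phenyl]-3-hydroxypropanoyl]oxazolidin-2-one
Product: 8 (2S,3R)-2-(benzyloxy)-3-[4-(benzyloxy)phenyl]-3-hydroxy-N-methoxy-N-methylpropanamide
Conditions: MeNHOMe·HCl, AlMe3, CH2Cl2, −10 °C → rt
Reagents that add atoms: N,O-dimethylhydroxylamine hydrochloride, Cl.CNOC
Why: Weinreb transamidation of the imide with the dimethylaluminium amide; the free aldol hydroxyl binds aluminium and directs attack to the exocyclic carbonyl, and the auxiliary 2 is recovered.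

Step 4
Reactants: 9 4-bromo-3-chlorophenol
Product: 10 4-(benzyloxy)-1-bromo-2-chlorobenzene
Conditions: BnBr, K2CO3, DMF, rt
Reagents that add atoms: benzyl bromide, BrCc1ccccc1
Why: Williamson ether synthesis on a phenol; it installs the future O7 benzyl ether that later acidifies H8.

Step 5
Reactants: 10 4-(benzyloxy)-1-bromo-2-chlorobenzene; 8 (2S,3R)-2-(benzyloxy)-3-[4-(benzyloxy)phenyl]-3-hydroxy-N-methoxy-N-methylpropanamide
Product: 12 (2S,3R)-2-(benzyloxy)-1-[4-(benzyloxy)-2-chlorophenyl]-3-[4-(benzyloxy)phenyl]-3-hydroxypropan-1-one, via arylmagnesium chloride 11 (not isolated)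
Conditions: 10, iPrMgCl·LiCl, THF, 0 °C → rt; 8 pre-treated with iPrMgCl (1 equiv), THF, −20 °C; combine, 0 °C → rt; aq NH4Cl, 0 °C
Reagents that add atoms: none
Why: Bromine–magnesium exchange (chlorine is untouched) followed by Weinreb ketone synthesis; the chelated tetrahedral magnesium adduct survives until work-up, so no ketone is exposed to base and the C3 centre should not epimerise, while the hydroxyl is carried as its magnesium alkoxide.

Step 6
Reactants: 12 (2S,3R)-2-(benzyloxy)-1-[4-(benzyloxy)-2-chlorophenyl]-3-[4-(benzyloxy)phenyl]-3-hydroxypropan-1-one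
Product: 13 (1R,2S,3R)-2-(benzyloxy)-1-[4-(benzyloxy)-2-chlorophenyl]-3-[4-(benzyloxy)phenyl]propane-1,3-diol
Conditions: Me4NBH(OAc)3, MeCN/AcOH, −30 °C
Reagents that add atoms: none
Why: Evans–Saksena reduction; the C2 hydroxyl exchanges onto boron and hydride is delivered intramolecularly through a chair transition state, which should give the 1,3-anti diol and thus C4 (R) anti to O3, the relation that becomes 3,4-cis.

Step 7
Reactants: 13 (1R,2S,3R)-2-(benzyloxy)-1-[4-(benzyloxy)-2-chlorophenyl]-3-[4-(benzyloxy)phenyl]propane-1,3-diol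
Product: 17 (2R,3R,4R)-3,7-bis(benzyloxy)-2-[4-(benzyloxy)phenyl]chromane-4,8-diol, via dilithium alkoxide aryne 14 (not isolated), via 8-lithio flavan 15 (not isolated), via 8-boronate 16 (not isolated)
Conditions: lithium 2,2,6,6-tetramethylpiperidide (4.5 equiv), THF, −78 → −20 °C; B(OMe)3, −78 → 0 °C; 30% H2O2, 0 °C → rt
Reagents that add atoms: hydrogen peroxide, OO
Why: Proposed new method: the amide base first forms both lithium alkoxides of 13 and then removes H8, the one ring proton flanked by chlorine and the C7 benzyloxy group, and on warming the 2-chloroaryllithium loses LiCl to give the C8–C8a aryne 14. The C2 alkoxide adds to C8a in a 6-exo-dig closure of ring C, whereas the C4 alkoxide cannot compete because its addition would need a four-membered ring. Tether length and the inductive pull of the C7 oxygen both place oxygen on C8a and the carbanion on C8, so the 2,6-dioxygenated aryllithium 15 should result; it is borylated by B(OMe)3 to 16 and oxidised by H2O2 with carbon-to-oxygen migration to the C8 phenol. The closest known reaction type is the base-induced benzyne cyclisation of tethered alkoxides to chromans with electrophilic capture of the resulting arylmetal; running cyclisation, borylation and oxidation as one operation on a stereodefined dialkoxide is what is new. No stereocentre is formed, and because the C–O bond is made at the arene carbon C2 keeps its configuration, so the syn C2/C3 and anti C3/C4 relations of 13 become 2,3-cis and 3,4-cis. The selectivities needed are deprotonation at C8 rather than at a benzylic ether position and addition of oxygen rather than of the amide to the aryne, secured by the acidity of H8, the intramolecularity of the alkoxide and the bulk of the base.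

Step 8
Reactants: 17 (2R,3R,4R)-3,7-bis(benzyloxy)-2-[4-(benzyloxy)phenyl]chromane-4,8-diol
Product: 18 (2R,3R,4R)-3,7,8-tris(benzyloxy)-2-[4-(benzyloxy)phenyl]chroman-4-ol
Conditions: BnBr (1.1 equiv), K2CO3, acetone, 50 °C
Reagents that add atoms: benzyl bromide, BrCc1ccccc1
Why: Williamson ether synthesis; carbonate deprotonates only the C8 phenol, so the secondary C4 hydroxyl stays free.

Step 9
Reactants: 18 (2R,3R,4R)-3,7,8-tris(benzyloxy)-2-[4-(benzyloxy)phenyl]chroman-4-ol
Product: 19 (2R,3S,4R)-3,7,8-tris(benzyloxy)-2-[4-(benzyloxy)phenyl]-4-[(tert-butyldimethylsilyl)oxy]chromane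
Conditions: TBSCl, imidazole, DMF, 40 °C
Reagents that add atoms: tert-butyldimethylsilyl chloride, CC(C)(C)[Si](C)(C)Cl
Why: Silylation of a secondary alcohol under basic conditions, which avoid ionising the benzylic C4–O bond; the hindered silyl ether makes this unit an acceptor only (the 3S label reflects a priority change, not a change at C3).

Step 10
Reactants: 18 (2R,3R,4R)-3,7,8-tris(benzyloxy)-2-[4-(benzyloxy)phenyl]chroman-4-ol
Product: 20 (2R,3R,4R)-3,7,8-tris(benzyloxy)-2-[4-(benzyloxy)phenyl]-6-bromochroman-4-ol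
Conditions: NBS (1.0 equiv), CH2Cl2, −40 °C
Reagents that add atoms: N-bromosuccinimide, O=C1CCC(=O)N1Br
Why: Electrophilic aromatic bromination; C6 is the only position ortho to O7 and para to O1, far more activated than ring B or C5, so the bromine should enter there and block the nucleophilic site of the future top unit.

Step 11
Reactants: 20 (2R,3R,4R)-3,7,8-tris(benzyloxy)-2-[4-(benzyloxy)phenyl]-6-bromochroman-4-ol
Product: 21 (2R,3S,4R)-3,7,8-tris(benzyloxy)-2-[4-(benzyloxy)phenyl]-6-bromochroman-4-yl acetate
Conditions: Ac2O, Et3N, DMAP (cat.), CH2Cl2, 0 °C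
Reagents that add atoms: acetic anhydride, CC(=O)OC(C)=O
Why: Acylation of a secondary alcohol under basic conditions; it turns the C4 hydroxyl into a leaving group that a catalytic Lewis acid can remove at low temperature.

Step 12
Reactants: 21 (2R,3S,4R)-3,7,8-tris(benzyloxy)-2-[4-(benzyloxy)phenyl]-6-bromochroman-4-yl acetate; 19 (2R,3S,4R)-3,7,8-tris(benzyloxy)-2-[4-(benzyloxy)phenyl]-4-[(tert-butyldimethylsilyl)oxy]chromane
Product: 22 6-bromo-3,7,8,4'-tetra-O-benzylepioritin-(4β→6)-3,7,8,4'-tetra-O-benzyl-4-O-(tert-butyldimethylsilyl)epioritin-4α-ol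
Conditions: 21 (1 equiv), 19 (2 equiv), Me3SiOTf (0.2 equiv), 4 Å MS, CH2Cl2, −78 °C; Et3N quench
Reagents that add atoms: none
Why: Lewis-acid ionisation of the C4 acetate to the flavan-4-yl cation (stabilised by O7 through C4a and by O1) and Friedel–Crafts attack by C6 of 19, the standard interflavan coupling; the nucleophile should enter anti to the O3 benzyl ether of the 2,3-cis donor to give the 4β bond, the bromine prevents the donor adding to itself, and excess 19 is recovered.

Step 13
Reactants: 22 6-bromo-3,7,8,4'-tetra-O-benzylepioritin-(4β→6)-3,7,8,4'-tetra-O-benzyl-4-O-(tert-butyldimethylsilyl)epioritin-4α-ol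
Product: 23 6-bromo-3,7,8,4'-tetra-O-benzylepioritin-(4β→6)-3,7,8,4'-tetra-O-benzylepioritin-4α-ol
Conditions: Bu4NF, AcOH, THF, 0 °C → rt
Reagents that add atoms: none
Why: Fluoride cleavage of the silyl ether under buffered conditions; benzyl ethers, the aryl bromide and the interflavan bond are inert to it.

Step 14
Reactants: 23 6-bromo-3,7,8,4'-tetra-O-benzylepioritin-(4β→6)-3,7,8,4'-tetra-O-benzylepioritin-4α-ol
Product: 24 6-bromo-3,7,8,4'-tetra-O-benzylepioritin-(4β→6)-4-O-acetyl-3,7,8,4'-tetra-O-benzylepioritin-4α-ol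
Conditions: Ac2O, Et3N, DMAP (cat.), CH2Cl2, 0 °C
Reagents that add atoms: acetic anhydride, CC(=O)OC(C)=O
Why: Acylation as in step 11; the only hydroxyl of 23 is the C4 hydroxyl of its lower unit, which now becomes the leaving group of a dimeric donor.

Step 15
Reactants: 24 6-bromo-3,7,8,4'-tetra-O-benzylepioritin-(4β→6)-4-O-acetyl-3,7,8,4'-tetra-O-benzylepioritin-4α-ol; 19 (2R,3S,4R)-3,7,8-tris(benzyloxy)-2-[4-(benzyloxy)phenyl]-4-[(tert-butyldimethylsilyl)oxy]chromane
Product: 25 6-bromo-3,7,8,4'-tetra-O-benzylepioritin-(4β→6)-3,7,8,4'-tetra-O-benzylepioritin-(4β→6)-3,7,8,4'-tetra-O-benzyl-4-O-(tert-butyldimethylsilyl)epioritin-4α-ol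
Conditions: 24 (1 equiv), 19 (2 equiv), Me3SiOTf (0.2 equiv), 4 Å MS, CH2Cl2, −78 °C; Et3N quench
Reagents that add atoms: none
Why: Second flavan-4-yl cation coupling of the same kind; the donor has no free C6 (one is brominated, one substituted), so only C6 of 19 can react, again anti to the O3 benzyl ether to give the second 4β bond.

Step 16
Reactants: 25 6-bromo-3,7,8,4'-tetra-O-benzylepioritin-(4β→6)-3,7,8,4'-tetra-O-benzylepioritin-(4β→6)-3,7,8,4'-tetra-O-benzyl-4-O-(tert-butyldimethylsilyl)epioritin-4α-ol
Product: 26 6-bromo-3,7,8,4'-tetra-O-benzylepioritin-(4β→6)-3,7,8,4'-tetra-O-benzylepioritin-(4β→6)-3,7,8,4'-tetra-O-benzylepioritin-4α-ol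
Conditions: Bu4NF, AcOH, THF, 0 °C → rt
Reagents that add atoms: none
Why: Fluoride desilylation as in step 13, done while all phenols are still benzylated so that no oxidation-prone catechol is exposed to fluoride.

Step 17
Reactants: 26 6-bromo-3,7,8,4'-tetra-O-benzylepioritin-(4β→6)-3,7,8,4'-tetra-O-benzylepioritin-(4β→6)-3,7,8,4'-tetra-O-benzylepioritin-4α-ol
Product: 27 epioritin-(4β→6)-epioritin-(4β→6)-epioritin-4α-ol
Conditions: H2 (1 atm), Pd(OH)2/C, NaOAc, THF/MeOH/H2O, rt
Reagents that add atoms: none
Why: Catalytic hydrogenolysis of the twelve benzyl ethers together with hydrodebromination of C6; acetate buffers the HBr so that the acid-labile C4–O and C4–aryl bonds should survive, and no stereocentre is involved.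

## Compound list

1 | benzyloxyacetic acid | OC(=O)COCc1ccccc1 | starting material
2 | (S)-4-benzyloxazolidin-2-one | O=C1OC[C@H](Cc2ccccc2)N1 | starting material
3 | benzyloxyacetic pivalic anhydride | CC(C)(C)C(=O)OC(=O)COCc1ccccc1 | intermediate
4 | (S)-4-benzyl-3-[(benzyloxy)acetyl]oxazolidin-2-one | O=C1OC[C@H](Cc2ccccc2)N1C(=O)COCc1ccccc1 | intermediate
5 | 4-(benzyloxy)benzaldehyde | O=Cc1ccc(OCc2ccccc2)cc1 | starting material
6 | dibutylboron (Z)-enolate of 4 | CCCCB(CCCC)O/C(=C\OCc1ccccc1)N1C(=O)OC[C@@H]1Cc1ccccc1 | intermediate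
7 | (S)-4-benzyl-3-[(2S,3R)-2-(benzyloxy)-3-[4-(benzyloxy)phenyl]-3-hydroxypropanoyl]oxazolidin-2-one | O=C1OC[C@H](Cc2ccccc2)N1C(=O)[C@@H](OCc1ccccc1)[C@H](O)c1ccc(OCc2ccccc2)cc1 | intermediate
8 | (2S,3R)-2-(benzyloxy)-3-[4-(benzyloxy)phenyl]-3-hydroxy-N-methoxy-N-methylpropanamide | CON(C)C(=O)[C@@H](OCc1ccccc1)[C@H](O)c1ccc(OCc2ccccc2)cc1 | intermediate
9 | 4-bromo-3-chlorophenol | Oc1ccc(Br)c(Cl)c1 | starting material
10 | 4-(benzyloxy)-1-bromo-2-chlorobenzene | Clc1cc(OCc2ccccc2)ccc1Br | intermediate
11 | [4-(benzyloxy)-2-chlorophenyl]magnesium chloride | Clc1cc(OCc2ccccc2)ccc1[Mg]Cl | intermediate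
12 | (2S,3R)-2-(benzyloxy)-1-[4-(benzyloxy)-2-chlorophenyl]-3-[4-(benzyloxy)phenyl]-3-hydroxypropan-1-one | O=C(c1ccc(OCc2ccccc2)cc1Cl)[C@@H](OCc1ccccc1)[C@H](O)c1ccc(OCc2ccccc2)cc1 | intermediate
13 | (1R,2S,3R)-2-(benzyloxy)-1-[4-(benzyloxy)-2-chlorophenyl]-3-[4-(benzyloxy)phenyl]propane-1,3-diol | Clc1cc(OCc2ccccc2)ccc1[C@@H](O)[C@@H](OCc1ccccc1)[C@H](O)c1ccc(OCc2ccccc2)cc1 | intermediate
14 | dilithium dialkoxide of the C8–C8a aryne formed from 13 | C1#CC(OCc2ccccc2)=CC=C1[C@@H](O[Li])[C@@H](OCc1ccccc1)[C@H](O[Li])c1ccc(OCc2ccccc2)cc1 | intermediate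
15 | 8-lithio-3,7,4'-tri-O-benzylteracacidin, lithium 4-alkoxide | [Li]c1c(OCc2ccccc2)ccc2c1O[C@H](c1ccc(OCc3ccccc3)cc1)[C@H](OCc1ccccc1)[C@@H]2O[Li] | intermediate
16 | dimethyl 8-boronate of 3,7,4'-tri-O-benzylteracacidin, lithium 4-alkoxide | COB(OC)c1c(OCc2ccccc2)ccc2c1O[C@H](c1ccc(OCc3ccccc3)cc1)[C@H](OCc1ccccc1)[C@@H]2O[Li] | intermediate
17 | (2R,3R,4R)-3,7-bis(benzyloxy)-2-[4-(benzyloxy)phenyl]chromane-4,8-diol (3,7,4'-tri-O-benzylteracacidin) | Oc1c(OCc2ccccc2)ccc2c1O[C@H](c1ccc(OCc3ccccc3)cc1)[C@H](OCc1ccccc1)[C@@H]2O | intermediate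
18 | (2R,3R,4R)-3,7,8-tris(benzyloxy)-2-[4-(benzyloxy)phenyl]chroman-4-ol (3,7,8,4'-tetra-O-benzylteracacidin) | C(c1ccccc1)Oc1c(OCc2ccccc2)ccc2c1O[C@H](c1ccc(OCc3ccccc3)cc1)[C@H](OCc1ccccc1)[C@@H]2O | intermediate
19 | (2R,3S,4R)-3,7,8-tris(benzyloxy)-2-[4-(benzyloxy)phenyl]-4-[(tert-butyldimethylsilyl)oxy]chromane | C(c1ccccc1)Oc1c(OCc2ccccc2)ccc2c1O[C@H](c1ccc(OCc3ccccc3)cc1)[C@H](OCc1ccccc1)[C@@H]2O[Si](C)(C)C(C)(C)C | intermediate
20 | (2R,3R,4R)-3,7,8-tris(benzyloxy)-2-[4-(benzyloxy)phenyl]-6-bromochroman-4-ol | C(c1ccccc1)Oc1c(OCc2ccccc2)c(Br)cc2c1O[C@H](c1ccc(OCc3ccccc3)cc1)[C@H](OCc1ccccc1)[C@@H]2O | intermediate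
21 | (2R,3S,4R)-3,7,8-tris(benzyloxy)-2-[4-(benzyloxy)phenyl]-6-bromochroman-4-yl acetate | C(c1ccccc1)Oc1c(OCc2ccccc2)c(Br)cc2c1O[C@H](c1ccc(OCc3ccccc3)cc1)[C@H](OCc1ccccc1)[C@@H]2OC(C)=O | intermediate
22 | 6-bromo-3,7,8,4'-tetra-O-benzylepioritin-(4β→6)-3,7,8,4'-tetra-O-benzyl-4-O-(tert-butyldimethylsilyl)epioritin-4α-ol | C(c1ccccc1)Oc1ccc([C@H]2Oc3c(cc(Br)c(OCc4ccccc4)c3OCc3ccccc3)[C@H](c3cc4c(c(OCc5ccccc5)c3OCc3ccccc3)O[C@H](c3ccc(OCc5ccccc5)cc3)[C@H](OCc3ccccc3)[C@@H]4O[Si](C)(C)C(C)(C)C)[C@H]2OCc2ccccc2)cc1 | intermediate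
23 | 6-bromo-3,7,8,4'-tetra-O-benzylepioritin-(4β→6)-3,7,8,4'-tetra-O-benzylepioritin-4α-ol | C(c1ccccc1)Oc1ccc([C@H]2Oc3c(cc(Br)c(OCc4ccccc4)c3OCc3ccccc3)[C@H](c3cc4c(c(OCc5ccccc5)c3OCc3ccccc3)O[C@H](c3ccc(OCc5ccccc5)cc3)[C@H](OCc3ccccc3)[C@@H]4O)[C@H]2OCc2ccccc2)cc1 | intermediate
24 | 6-bromo-3,7,8,4'-tetra-O-benzylepioritin-(4β→6)-4-O-acetyl-3,7,8,4'-tetra-O-benzylepioritin-4α-ol | C(c1ccccc1)Oc1ccc([C@H]2Oc3c(cc(Br)c(OCc4ccccc4)c3OCc3ccccc3)[C@H](c3cc4c(c(OCc5ccccc5)c3OCc3ccccc3)O[C@H](c3ccc(OCc5ccccc5)cc3)[C@H](OCc3ccccc3)[C@@H]4OC(C)=O)[C@H]2OCc2ccccc2)cc1 | intermediate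
25 | 6-bromo-3,7,8,4'-tetra-O-benzylepioritin-(4β→6)-3,7,8,4'-tetra-O-benzylepioritin-(4β→6)-3,7,8,4'-tetra-O-benzyl-4-O-(tert-butyldimethylsilyl)epioritin-4α-ol | C(c1ccccc1)Oc1ccc([C@H]2Oc3c(cc(Br)c(OCc4ccccc4)c3OCc3ccccc3)[C@H](c3cc4c(c(OCc5ccccc5)c3OCc3ccccc3)O[C@H](c3ccc(OCc5ccccc5)cc3)[C@H](OCc3ccccc3)[C@H]4c3cc4c(c(OCc5ccccc5)c3OCc3ccccc3)O[C@H](c3ccc(OCc5ccccc5)cc3)[C@H](OCc3ccccc3)[C@@H]4O[Si](C)(C)C(C)(C)C)[C@H]2OCc2ccccc2)cc1 | intermediate
26 | 6-bromo-3,7,8,4'-tetra-O-benzylepioritin-(4β→6)-3,7,8,4'-tetra-O-benzylepioritin-(4β→6)-3,7,8,4'-tetra-O-benzylepioritin-4α-ol | C(c1ccccc1)Oc1ccc([C@H]2Oc3c(cc(Br)c(OCc4ccccc4)c3OCc3ccccc3)[C@H](c3cc4c(c(OCc5ccccc5)c3OCc3ccccc3)O[C@H](c3ccc(OCc5ccccc5)cc3)[C@H](OCc3ccccc3)[C@H]4c3cc4c(c(OCc5ccccc5)c3OCc3ccccc3)O[C@H](c3ccc(OCc5ccccc5)cc3)[C@H](OCc3ccccc3)[C@@H]4O)[C@H]2OCc2ccccc2)cc1 | intermediate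
27 | epioritin-(4β→6)-epioritin-(4β→6)-epioritin-4α-ol (CNP0140823.1) | Oc1ccc([C@H]2Oc3c(ccc(O)c3O)[C@H](c3cc4c(c(O)c3O)O[C@H](c3ccc(O)cc3)[C@H](O)[C@H]4c3cc4c(c(O)c3O)O[C@H](c3ccc(O)cc3)[C@H](O)[C@@H]4O)[C@H]2O)cc1 | target

## Step count and risk

Total: 17 steps. Longest linear sequence: 15 steps (1 → 4 → 7 → 8 → 12 → 13 → 17 → 18 → 20 → 21 → 22 → 23 → 24 → 25 → 26 → 27); steps 4 and 9 are side branches.

**Step 7 (key step, new as a single operation).**
- What may go wrong: protonation of the C8 aryllithium by the liberated amine before borylation; hydride transfer from the C2 carbinol carbon to the aryne in place of C–O bond formation; addition of the amide to the aryne; lithiation at a benzylic ether carbon followed by Wittig rearrangement.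
- Fallback, from 13 back to 17, using known reactions only: ring C is closed by palladium-catalysed intramolecular aryl chloride–alcohol coupling (Pd(OAc)2, 2-(di-tert-butylphosphino)-1,1'-binaphthyl, Cs2CO3, toluene, 70 °C). Only the C2 hydroxyl can form a ring, so this should give (2R,3R,4R)-3,7-bis(benzyloxy)-2-[4-(benzyloxy)phenyl]chroman-4-ol F1. Its C8 hydrogen lies between O1 and O7 and is removed by directed ortho-lithiation (s-BuLi, TMEDA, THF, −78 °C, one extra equivalent for the hydroxyl). B(OMe)3 and then H2O2 should return 17.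

**Step 12 (first coupling).**
- What may go wrong: competing ionisation of the silyl ether of 19 by the Lewis acid, with loss of the protecting group and oligomerisation; attack on the face syn to O3; acid-induced scrambling of the new bond.
- Fallback, from 20 back to 22: the hard Lewis acid is replaced by soft thiophilic activation. Compound 20 is treated with phenylmethanethiol and catalytic BF3·OEt2 (CH2Cl2, −40 °C) to give 4β-(benzylsulfanyl)-6-bromo-3,7,8,4'-tetra-O-benzylepioritin F2. F2 is then activated with AgBF4 (THF, 0 °C) in the presence of 19. Silver should leave the silyl ether untouched and deliver 22.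

**Step 15 (second coupling).**
- What may go wrong: the same processes as in step 12, plus slower attack because the cation now carries a bulky flavanyl group on ring A.
- Fallback, from 23 back to 25: 23 is converted with phenylmethanethiol and catalytic BF3·OEt2 into the dimeric thioether 6-bromo-3,7,8,4'-tetra-O-benzylepioritin-(4β→6)-4β-(benzylsulfanyl)-3,7,8,4'-tetra-O-benzylepioritin F3. F3 is coupled with 19 under AgBF4 to give 25.

**Step 5 (Grignard addition to the unprotected amide).**
- What may go wrong: retro-aldol cleavage of the magnesium aldolate; epimerisation next to the new ketone on work-up; sluggish bromine–magnesium exchange on the electron-rich arene.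
- Fallback, from 8 back to 12: the hydroxyl is protected first (Et3SiCl, imidazole) to give the triethylsilyl ether of 8, (2S,3R)-2-(benzyloxy)-3-[4-(benzyloxy)phenyl]-N-methoxy-N-methyl-3-[(triethylsilyl)oxy]propanamide F4. The aryllithium made from 10 (n-BuLi, THF, −78 °C) is added at −78 °C to give the silylated ketone (2S,3R)-2-(benzyloxy)-1-[4-(benzyloxy)-2-chlorophenyl]-3-[4-(benzyloxy)phenyl]-3-[(triethylsilyl)oxy]propan-1-one F5. HF·pyridine in THF then releases 12.

**Step 17 (final hydrogenolysis).**
- What may go wrong: hydrogenolysis of the benzylic C4–O bond of the bottom unit; acid-induced cleavage of an interflavan bond if HBr is not buffered; incomplete removal of twelve benzyl groups.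
- Fallback, from 25 back to 27: the order of the last two operations is reversed so that the benzylic oxygen stays masked during hydrogenation. Compound 25 is hydrogenolysed (H2, Pd(OH)2/C, NaOAc, THF/MeOH) to the free phenolic silyl ether epioritin-(4β→6)-epioritin-(4β→6)-4-O-(tert-butyldimethylsilyl)epioritin-4α-ol F6. The silyl group is then removed with HF·pyridine in THF/pyridine at 0 °C under argon to give 27.

## Further compounds

F1 | step 7 | (2R,3R,4R)-3,7-bis(benzyloxy)-2-[4-(benzyloxy)phenyl]chroman-4-ol | c1(OCc2ccccc2)ccc2c(c1)O[C@H](c1ccc(OCc3ccccc3)cc1)[C@H](OCc1ccccc1)[C@@H]2O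
F2 | step 12 | 4β-(benzylsulfanyl)-6-bromo-3,7,8,4'-tetra-O-benzylepioritin | C(c1ccccc1)Oc1c(OCc2ccccc2)c(Br)cc2c1O[C@H](c1ccc(OCc3ccccc3)cc1)[C@H](OCc1ccccc1)[C@H]2SCc1ccccc1
F3 | step 15 | 6-bromo-3,7,8,4'-tetra-O-benzylepioritin-(4β→6)-4β-(benzylsulfanyl)-3,7,8,4'-tetra-O-benzylepioritin | C(c1ccccc1)Oc1ccc([C@H]2Oc3c(cc(Br)c(OCc4ccccc4)c3OCc3ccccc3)[C@H](c3cc4c(c(OCc5ccccc5)c3OCc3ccccc3)O[C@H](c3ccc(OCc5ccccc5)cc3)[C@H](OCc3ccccc3)[C@H]4SCc3ccccc3)[C@H]2OCc2ccccc2)cc1
F4 | step 5 | (2S,3R)-2-(benzyloxy)-3-[4-(benzyloxy)phenyl]-N-methoxy-N-methyl-3-[(triethylsilyl)oxy]propanamide | CON(C)C(=O)[C@@H](OCc1ccccc1)[C@H](O[Si](CC)(CC)CC)c1ccc(OCc2ccccc2)cc1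
F5 | step 5 | (2S,3R)-2-(benzyloxy)-1-[4-(benzyloxy)-2-chlorophenyl]-3-[4-(benzyloxy)phenyl]-3-[(triethylsilyl)oxy]propan-1-one | O=C(c1ccc(OCc2ccccc2)cc1Cl)[C@@H](OCc1ccccc1)[C@H](O[Si](CC)(CC)CC)c1ccc(OCc2ccccc2)cc1
F6 | step 17 | epioritin-(4β→6)-epioritin-(4β→6)-4-O-(tert-butyldimethylsilyl)epioritin-4α-ol | Oc1ccc([C@H]2Oc3c(ccc(O)c3O)[C@H](c3cc4c(c(O)c3O)O[C@H](c3ccc(O)cc3)[C@H](O)[C@H]4c3cc4c(c(O)c3O)O[C@H](c3ccc(O)cc3)[C@H](O)[C@@H]4O[Si](C)(C)C(C)(C)C)[C@H]2O)cc1
A1 | alternative 1 | trans-epoxide substrate: 7,8,4'-tri-O-benzylteracacidin 3,4-acetonide bearing at C6 an oxiranyl group whose other carbon carries the (4-bromo-2,3-bis(benzyloxy)phenoxy)(4-pivaloyloxyphenyl)methyl group | Brc1ccc(O[C@H](c2ccc(OC(=O)C(C)(C)C)cc2)[C@@H]2O[C@H]2c2cc3c(c(OCc4ccccc4)c2OCc2ccccc2)O[C@H](c2ccc(OCc4ccccc4)cc2)[C@H](OC(C)(C)O5)[C@@H]35)c(OCc2ccccc2)c1OCc1ccccc1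
A2 | alternative 1 | 6-bromo middle unit (ring B pivalate, free 3-hydroxyl) bonded 4β to C6 of 7,8,4'-tri-O-benzylteracacidin 3,4-acetonide | Brc1cc2c(c(OCc9ccccc9)c1OCc9ccccc9)O[C@H](c3ccc(OC(=O)C(C)(C)C)cc3)[C@H](O)[C@H]2c7cc8c(c(OCc9ccccc9)c7OCc9ccccc9)O[C@H](c3ccc(OCc9ccccc9)cc3)[C@H](OC(C)(C)O5)[C@@H]85
A3 | alternative 2 | 1,2-bis(benzyloxy)-3-iodobenzene | Ic1cccc(OCc2ccccc2)c1OCc1ccccc1
A4 | alternative 2 | (1R,2S)-3-bromo-1-[4-(benzyloxy)phenyl]-2-(methoxymethoxy)propan-1-ol | O[C@H](c1ccc(OCc2ccccc2)cc1)[C@H](OCOC)CBr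
A5 | alternative 2 | 7,8,4'-tri-O-benzyl-3-O-(methoxymethyl)epioritin | C(c9ccccc9)Oc1ccc2c(c1OCc9ccccc9)O[C@H](c3ccc(OCc9ccccc9)cc3)[C@H](OCOC)C2
A6 | alternative 3 | 3,4-bis(benzyloxy)-2-hydroxybenzaldehyde diallyl acetal | C=CCOC(OCC=C)c1ccc(OCc2ccccc2)c(OCc2ccccc2)c1O
A7 | alternative 3 | (Z)-2-[4-(benzyloxy)phenyl]ethenyl pivalate | CC(C)(C)C(=O)O/C=C\c1ccc(OCc2ccccc2)cc1
A8 | alternative 3 | 7,8,4'-tri-O-benzylteracacidin 3-pivalate 4-allyl ether | C(c9ccccc9)Oc1ccc2c(c1OCc9ccccc9)O[C@H](c3ccc(OCc9ccccc9)cc3)[C@H](OC(=O)C(C)(C)C)[C@@H]2OCC=C
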